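**Plan**

- Retrosynthesis (numbering in the remark below): the 12,13-epoxide, both acetates, and the C15=C17 methylene with the C1–H are taken back to a macrocyclic butenolide. The 14-membered ring is then cut at C2–C3, and the open chain at C14–C1 (Stille), C8–C9 (Nozaki–Hiyama–Kishi) and C7–C8 (B-alkyl Suzuki).
- Enabling feature: the cis-fused lactone ring (O, C2, C1, C15, C16) is a masked 2-silyloxyfuran whose C5 (= C2) is a γ-nucleophile. Its ring neighbour C3 is a carbinol carbon next to the C4 methyl stereocentre, so a C3 aldehyde can be attacked by C2 to close the carbocycle and set the C2/C3 diol pattern in one event.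
- Forward: geranyl acetate gives the C9–C14 aldehyde and an auxiliary-controlled allylation gives the C3–C8 vinyl iodide. The chain is joined, the butenolide attached, converted into silyloxyfuran/aldehyde and cyclised; ring fusion, methylene, acetates and epoxide follow on the macrocycle.
- Stereochemistry: C4 from the oxazolidinone auxiliary; C9 from CBS reduction; C3 (Felkin–Anh) and C2 (threo addition) from C4 in the key step; C1 from conjugate reduction anti to the C2 substituent; C12/C13 from Shi epoxidation.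

Key step: step 14

Remark: target numbering is used for all intermediates: C1 lactone β-carbon, C2 lactone γ-carbon, C3 CH(OAc), C4 CH(CH3), C8 C(=CH2), C9 CH(OAc), C12/C13 epoxide, C15/C16/C17 lactone α-carbon, carbonyl and exocyclic CH2. The configuration read from the SMILES is 1S,2R,3R,4S,9S,12R,13R, with a cis lactone, a syn C2-O/C3-O/C4-CH3 triad and an epoxide derived from an (E)-alkene.

**Route**

Step 1
Reactants: 1 geranyl acetate
Product: 2 (2E)-5-(3,3-dimethyloxiran-2-yl)-3-methylpent-2-en-1-yl acetate (racemic oxirane)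
Conditions: mCPBA (1.05 equiv), NaHCO3, CH2Cl2, 0 °C
Reagents that add atoms: mCPBA, OOC(=O)c1cccc(Cl)c1
Why: Prilezhaev epoxidation should take the remote, electron-rich 6,7-alkene because the 2,3-alkene is deactivated by the allylic acetate; the oxirane configuration is irrelevant as the ring is cleaved in step 2.

Step 2
Reactants: 2 (2E)-5-(3,3-dimethyloxiran-2-yl)-3-methylpent-2-en-1-yl acetate
Product: 3 (2E)-3-methyl-6-oxohex-2-en-1-yl acetate
Conditions: H5IO6 (1.2 equiv), THF/H2O, 0 °C
Reagents that add atoms: none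
Why: Periodic acid should hydrolyse the epoxide and cleave the glycol in one pot (oxidative glycol cleavage), leaving the allylic acetate and the (E)-alkene untouched.

Step 3
Reactants: 4 (4R)-4-benzyl-3-propanoyl-1,3-oxazolidin-2-one; 5 allyl iodide
Product: 6 (4R)-4-benzyl-3-[(2S)-2-methylpent-4-enoyl]-1,3-oxazolidin-2-one
Conditions: NaN(SiMe3)2 (1.1 equiv), THF, −78 °C; then 5 (3 equiv), −78 to −45 °C
Reagents that add atoms: none
Why: Evans asymmetric alkylation: the chelated (Z)-sodium enolate should be allylated on the face opposite the benzyl group, which sets the (S)-methyl stereocentre that becomes C4.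

Step 4
Reactants: 6 (4R)-4-benzyl-3-[(2S)-2-methylpent-4-enoyl]-1,3-oxazolidin-2-one
Product: 7 (2S)-N-methoxy-N,2-dimethylpent-4-enamide
Conditions: MeNH(OMe)·HCl (3 equiv), AlMe3 (3 equiv), CH2Cl2, −10 °C to rt
Reagents that add atoms: N,O-dimethylhydroxylamine hydrochloride, CNOC.Cl
Why: Aluminium amide transamidation (Weinreb amide formation) should cleave the exocyclic imide carbonyl without touching the α-stereocentre and gives an acyl group that is later reduced to the C3 aldehyde.

Step 5
Reactants: 7 (2S)-N-methoxy-N,2-dimethylpent-4-enamide; 8 (1-bromovinyl)trimethylsilane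
Product: 10 (2S)-N-methoxy-N,2-dimethyl-6-(trimethylsilyl)hept-6-enamide, via B-alkyl-9-BBN adduct 9 (not isolated)
Conditions: 9-BBN (1.2 equiv), THF, 0 °C to rt; then 8 (1.3 equiv), Pd(dppf)Cl2 (5 mol %), AsPh3 (5 mol %), Cs2CO3 (3 equiv), DMF/H2O, rt
Reagents that add atoms: none
Why: Anti-Markovnikov hydroboration of the terminal alkene followed by B-alkyl Suzuki–Miyaura coupling with the 1-silylvinyl bromide should form C7–C8 and place at C8 a 1,1-disubstituted alkene with a handle for halogenation.

Step 6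
Reactants: 10 (2S)-N-methoxy-N,2-dimethyl-6-(trimethylsilyl)hept-6-enamide
Product: 11 (2S)-6-iodo-N-methoxy-N,2-dimethylhept-6-enamide
Conditions: NIS (1.3 equiv), MeCN/ClCH2CN (4:1), 0 °C
Reagents that add atoms: N-iodosuccinimide, IN1C(=O)CCC1=O
Why: Ipso-iododesilylation: iodonium attack at the silicon-bearing carbon gives a β-silyl-stabilised cation that loses the silyl group, which should deliver the 2-iodo-1-alkene needed for the chromium coupling.

Step 7
Reactants: 11 (2S)-6-iodo-N-methoxy-N,2-dimethylhept-6-enamide; 3 (2E)-3-methyl-6-oxohex-2-en-1-yl acetate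
Product: 12 (2E,11S)-6-hydroxy-12-[methoxy(methyl)amino]-3,11-dimethyl-7-methylidene-12-oxododec-2-en-1-yl acetate (both C6 epimers; C6 = target C9)
Conditions: CrCl2 (4 equiv), NiCl2 (2 mol %), DMSO, rt
Reagents that add atoms: none
Why: Nozaki–Hiyama–Kishi coupling: the alkenylchromium species should add to the aldehyde in the presence of the acetate and the Weinreb amide and form C8–C9; the carbinol configuration is not controlled here and is set in steps 8 and 9.

Step 8
Reactants: 12 the epimeric allylic alcohols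
Product: 13 (2E,11S)-12-[methoxy(methyl)amino]-3,11-dimethyl-7-methylidene-6,12-dioxododec-2-en-1-yl acetate
Conditions: Dess–Martin periodinane (1.3 equiv), NaHCO3, CH2Cl2, 0 °C to rt
Reagents that add atoms: none
Why: Dess–Martin oxidation should convert both epimers into one α-methylene ketone under non-acidic conditions.

Step 9
Reactants: 13 the α-methylene ketone
Product: 14 (2E,6S,11S)-6-hydroxy-12-[methoxy(methyl)amino]-3,11-dimethyl-7-methylidene-12-oxododec-2-en-1-yl acetate
Conditions: (R)-2-methyl-CBS-oxazaborolidine (0.3 equiv), catecholborane (1.6 equiv), toluene, −78 °C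
Reagents that add atoms: none
Why: Corey–Bakshi–Shibata reduction: with the 2-substituted vinyl group as the large and the CH2 chain as the small substituent, the (R)-oxazaborolidine should deliver hydride to give the (S)-carbinol (target C9), and catecholborane at low temperature spares alkenes, acetate and amide.

Step 10
Reactants: 15 4-bromofuran-2(5H)-one
Product: 16 4-(tributylstannyl)furan-2(5H)-one
Conditions: (Bu3Sn)2 (1.1 equiv), Pd(PPh3)4 (3 mol %), toluene, 100 °C
Reagents that add atoms: hexabutylditin, CCCC[Sn](CCCC)(CCCC)[Sn](CCCC)(CCCC)CCCC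
Why: Palladium-catalysed stannylation of the β-bromo enoate (oxidative addition, tin–tin transmetalation, reductive elimination) should give the β-stannyl butenolide as the C1–C2–C15–C16 building block.

Step 11
Reactants: 14 the (6S)-allylic alcohol acetate; 16 4-(tributylstannyl)furan-2(5H)-one
Product: 17 (2S,7S,10E)-7-hydroxy-N-methoxy-N,2,10-trimethyl-6-methylidene-12-(5-oxo-2,5-dihydrofuran-3-yl)dodec-10-enamide
Conditions: Pd2(dba)3 (3 mol %), LiCl (3 equiv), DMF, 45 °C
Reagents that add atoms: none
Why: Stille coupling of the primary allylic acetate through a π-allylpalladium chloride should join the vinyl stannane at the unhindered allyl terminus with retention of the (E)-alkene and form C14–C1; the free secondary alcohol and the amide are tolerated.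

Step 12
Reactants: 17 the hydroxy butenolide amide
Product: 18 (2S,7S,10E)-N-methoxy-N,2,10-trimethyl-6-methylidene-7-(triisopropylsilyloxy)-12-[5-(triisopropylsilyloxy)furan-3-yl]dodec-10-enamide
Conditions: iPr3SiOTf (2.5 equiv), Et3N (4 equiv), CH2Cl2, 0 °C
Reagents that add atoms: triisopropylsilyl triflate, CC(C)[Si](OS(=O)(=O)C(F)(F)F)(C(C)C)C(C)C
Why: O-silylation of the butenolide carbonyl and loss of a ring γ-proton should give the aromatic 2-silyloxyfuran (soft enolisation, favoured over deprotonation at C14 by aromatisation), and the same reagent protects the C9 alcohol.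

Step 13
Reactants: 18 the bis-silylated Weinreb amide
Product: 19 (2S,7S,10E)-2,10-dimethyl-6-methylidene-7-(triisopropylsilyloxy)-12-[5-(triisopropylsilyloxy)furan-3-yl]dodec-10-enal
Conditions: iBu2AlH (1.3 equiv), THF, −78 °C; aq. potassium sodium tartrate, 0 °C
Reagents that add atoms: none
Why: The Weinreb amide should be reduced through a stable chelated aluminium hemiaminal to the aldehyde without epimerisation at C4, while the silyl dienol ether, which has no carbonyl group, is inert to the hydride.

Step 14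
Reactants: 19 the silyloxyfuran aldehyde
Product: 20 macrocyclic butenolide: 14-membered carbocycle C1–C14 fused at C1–C2 to a furan-2(5H)-one (C15=C1), with 3-OH, 4-CH3, 8-methylidene, 9-OSi(iPr)3, 12-CH3 and a (12E)-alkene; 2R,3R,4S,9S
Conditions: 19 added by syringe pump over 8 h to BF3·OEt2 (3 equiv), CH2Cl2, −78 °C (final 1 mM); aq. NaHCO3
Reagents that add atoms: none
Why: Proposed new method: BF3 activates the C3 aldehyde and C5 of the 2-silyloxyfuran (C2 of the target) attacks it in an intramolecular vinylogous Mukaiyama aldol addition, the silyl group being lost to fluoride to leave the butenolide; the closest known reaction type is the intermolecular BF3-promoted addition of 2-silyloxyfurans to aldehydes, which has not been used to close a carbocyclic macrocycle. The 14-membered ring (C1 to C14) closes in a 14-exo-trig mode with respect to the aldehyde, the furan C4–C5 bond lying inside the new ring. C3 should be set R by Felkin–Anh attack anti to the C5 chain of the (4S)-α-methyl aldehyde under the non-chelating Lewis acid, and C2 should be set R by the threo (syn) preference of silyloxyfuran additions through a synclinal open transition state. The step needs γ- over α-attack, which the furan dienol ether provides, and ring closure over oligomerisation, which slow addition to high dilution and the low strain of a 14-membered ring should secure. It also needs the aldehyde to react with the furan and not with the C8 methylene in a carbonyl-ene reaction; the silyloxyfuran is far more nucleophilic and the allylic silyl ether deactivates and shields that alkene.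

Step 15
Reactants: 20 the macrocyclic hydroxy butenolide
Product: 21 the 3-O-triethylsilyl ether of 20 (2R,3R,4S,9S)
Conditions: Et3SiCl (1.5 equiv), imidazole (3 equiv), DMF, 0 °C to rt
Reagents that add atoms: chlorotriethylsilane, CC[Si](Cl)(CC)CC
Why: Silylation with the silyl chloride and imidazole should protect the C3 alcohol without a silyl triflate that could enolise the butenolide and scramble C2.

Step 16
Reactants: 21 the bis-silylated macrocyclic butenolide
Product: 22 the cis-fused saturated γ-lactone (C15 = CH2), 1S,2R,3R,4S,9S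
Conditions: Cu(OAc)2·H2O (5 mol %), 1,2-bis(diphenylphosphino)benzene (5 mol %), PhSiH3 (1.5 equiv), t-BuOH (2 equiv), toluene, 0 °C to rt
Reagents that add atoms: none
Why: Copper hydride conjugate reduction: the phosphine-ligated copper hydride should add to C1 from the face opposite the C3 side chain on C2, so that H1 and H2 become cis (1S), and it leaves the isolated C8 and C12 alkenes alone.

Step 17
Reactants: 22 the saturated lactone
Product: 25 the α-methylene lactone bis-silyl ether (1S,2R,3R,4S,9S), via Mannich base 23 (not isolated), via methiodide 24 (not isolated)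
Conditions: LiN(iPr)2 (1.3 equiv), THF, −78 °C; CH2=NMe2 iodide (3 equiv), −78 to 0 °C; then MeI (excess), MeOH/CH2Cl2, rt; then aq. NaHCO3, CH2Cl2, rt
Reagents that add atoms: N,N-dimethylmethyleneiminium iodide, C=[N+](C)C.[I-]
Why: Mannich reaction of the lactone lithium enolate, N-methylation and E1cB loss of trimethylamine is the standard α-methylenation of γ-lactones and should install C17 without touching C1.

Step 18
Reactants: 25 the α-methylene lactone bis-silyl ether
Product: 26 the 3,9-diol (1S,2R,3R,4S,9S)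
Conditions: HF·pyridine, pyridine, THF, 0 °C to rt
Reagents that add atoms: none
Why: Fluoride cleavage of both silyl ethers should free the C3 and C9 alcohols under buffered conditions that the α-methylene lactone tolerates.

Step 19
Reactants: 26 the diol
Product: 27 the 3,9-diacetate with the (12E)-alkene (1S,2R,3R,4S,9S)
Conditions: Ac2O (4 equiv), pyridine, DMAP (0.1 equiv), CH2Cl2, 0 °C to rt
Reagents that add atoms: acetic anhydride, CC(=O)OC(C)=O
Why: DMAP-catalysed acylation should esterify both secondary alcohols.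

Step 20
Reactants: 27 the diacetate
Product: 28 the target, (1S,2R,3R,4S,9S,12R,13R)-3,9-diacetoxy-12,13-epoxycembra-8(19),15(17)-dien-16,2-olide
Conditions: D-fructose-derived ketone 1,2:4,5-di-O-isopropylidene-β-D-erythro-2,3-hexodiulo-2,6-pyranose (0.3 equiv), KHSO5 (1.5 equiv), K2CO3, Bu4NHSO4, Na2B4O7 buffer, MeCN/CH2(OMe)2/H2O, 0 °C
Reagents that add atoms: potassium peroxymonosulfate, [K+].[O-]S(=O)(=O)OO
Why: Shi epoxidation: the electrophilic chiral dioxirane should react only with the trisubstituted (12E)-alkene, not with the acetoxy-deactivated C8 methylene or the acrylate, and this ketone delivers oxygen in the sense that gives (R,R)-epoxides from (E)-trisubstituted alkenes, here 12R,13R.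

**Compound list**

1 | geranyl acetate, (2E)-3,7-dimethylocta-2,6-dien-1-yl acetate | CC(C)=CCC/C(C)=C/COC(C)=O | starting material
2 | (2E)-5-(3,3-dimethyloxiran-2-yl)-3-methylpent-2-en-1-yl acetate | CC(=O)OC/C=C(\C)CCC1OC1(C)C | intermediate
3 | (2E)-3-methyl-6-oxohex-2-en-1-yl acetate | CC(=O)OC/C=C(\C)CCC=O | intermediate
4 | (4R)-4-benzyl-3-propanoyl-1,3-oxazolidin-2-one | CCC(=O)N1[C@H](Cc2ccccc2)COC1=O | starting material
5 | allyl iodide | C=CCI | starting material
6 | (4R)-4-benzyl-3-[(2S)-2-methylpent-4-enoyl]-1,3-oxazolidin-2-one | C=CC[C@H](C)C(=O)N1[C@H](Cc2ccccc2)COC1=O | intermediate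
7 | (2S)-N-methoxy-N,2-dimethylpent-4-enamide | C=CC[C@H](C)C(=O)N(C)OC | intermediate
8 | (1-bromovinyl)trimethylsilane | C=C(Br)[Si](C)(C)C | starting material
9 | (2S)-5-(9-borabicyclo[3.3.1]nonan-9-yl)-N-methoxy-N,2-dimethylpentanamide | CON(C)C(=O)[C@@H](C)CCCB1C2CCCC1CCC2 | intermediate
10 | (2S)-N-methoxy-N,2-dimethyl-6-(trimethylsilyl)hept-6-enamide | CON(C)C(=O)[C@@H](C)CCCC(=C)[Si](C)(C)C | intermediate
11 | (2S)-6-iodo-N-methoxy-N,2-dimethylhept-6-enamide | CON(C)C(=O)[C@@H](C)CCCC(I)=C | intermediate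
12 | (2E,11S)-6-hydroxy-12-[methoxy(methyl)amino]-3,11-dimethyl-7-methylidene-12-oxododec-2-en-1-yl acetate, C6 epimers | CON(C)C(=O)[C@@H](C)CCCC(=C)C(O)CC/C(C)=C/COC(C)=O | intermediate
13 | (2E,11S)-12-[methoxy(methyl)amino]-3,11-dimethyl-7-methylidene-6,12-dioxododec-2-en-1-yl acetate | CON(C)C(=O)[C@@H](C)CCCC(=C)C(=O)CC/C(C)=C/COC(C)=O | intermediate
14 | (2E,6S,11S)-6-hydroxy-12-[methoxy(methyl)amino]-3,11-dimethyl-7-methylidene-12-oxododec-2-en-1-yl acetate | CON(C)C(=O)[C@@H](C)CCCC(=C)[C@@H](O)CC/C(C)=C/COC(C)=O | intermediate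
15 | 4-bromofuran-2(5H)-one | BrC1=CC(=O)OC1 | starting material
16 | 4-(tributylstannyl)furan-2(5H)-one | CCCC[Sn](CCCC)(CCCC)C1=CC(=O)OC1 | intermediate
17 | (2S,7S,10E)-7-hydroxy-N-methoxy-N,2,10-trimethyl-6-methylidene-12-(5-oxo-2,5-dihydrofuran-3-yl)dodec-10-enamide | CON(C)C(=O)[C@@H](C)CCCC(=C)[C@@H](O)CC/C(C)=C/CC1=CC(=O)OC1 | intermediate
18 | (2S,7S,10E)-N-methoxy-N,2,10-trimethyl-6-methylidene-7-(triisopropylsilyloxy)-12-[5-(triisopropylsilyloxy)furan-3-yl]dodec-10-enamide | CON(C)C(=O)[C@@H](C)CCCC(=C)[C@@H](O[Si](C(C)C)(C(C)C)C(C)C)CC/C(C)=C/Cc1coc(O[Si](C(C)C)(C(C)C)C(C)C)c1 | intermediate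
19 | (2S,7S,10E)-2,10-dimethyl-6-methylidene-7-(triisopropylsilyloxy)-12-[5-(triisopropylsilyloxy)furan-3-yl]dodec-10-enal | O=C[C@@H](C)CCCC(=C)[C@@H](O[Si](C(C)C)(C(C)C)C(C)C)CC/C(C)=C/Cc1coc(O[Si](C(C)C)(C(C)C)C(C)C)c1 | intermediate
20 | macrocyclic butenolide, 3-OH, 9-OSi(iPr)3, (2R,3R,4S,9S,12E) | C=C1CCC[C@H](C)[C@@H](O)[C@@H]2OC(=O)C=C2C/C=C(\C)CC[C@@H]1O[Si](C(C)C)(C(C)C)C(C)C | intermediate
21 | macrocyclic butenolide, 3-OSiEt3, 9-OSi(iPr)3, (2R,3R,4S,9S,12E) | C=C1CCC[C@H](C)[C@@H](O[Si](CC)(CC)CC)[C@@H]2OC(=O)C=C2C/C=C(\C)CC[C@@H]1O[Si](C(C)C)(C(C)C)C(C)C | intermediate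
22 | cis-fused saturated lactone, 3-OSiEt3, 9-OSi(iPr)3, (1S,2R,3R,4S,9S,12E) | C=C1CCC[C@H](C)[C@@H](O[Si](CC)(CC)CC)[C@@H]2OC(=O)C[C@@H]2C/C=C(\C)CC[C@@H]1O[Si](C(C)C)(C(C)C)C(C)C | intermediate
23 | 15-(dimethylaminomethyl) lactone (Mannich base, C15 epimers) | C=C1CCC[C@H](C)[C@@H](O[Si](CC)(CC)CC)[C@@H]2OC(=O)C(CN(C)C)[C@@H]2C/C=C(\C)CC[C@@H]1O[Si](C(C)C)(C(C)C)C(C)C | intermediate
24 | 15-(trimethylammoniomethyl) lactone iodide | C=C1CCC[C@H](C)[C@@H](O[Si](CC)(CC)CC)[C@@H]2OC(=O)C(C[N+](C)(C)C)[C@@H]2C/C=C(\C)CC[C@@H]1O[Si](C(C)C)(C(C)C)C(C)C.[I-] | intermediate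
25 | α-methylene lactone, 3-OSiEt3, 9-OSi(iPr)3, (1S,2R,3R,4S,9S,12E) | C=C1CCC[C@H](C)[C@@H](O[Si](CC)(CC)CC)[C@@H]2OC(=O)C(=C)[C@@H]2C/C=C(\C)CC[C@@H]1O[Si](C(C)C)(C(C)C)C(C)C | intermediate
26 | α-methylene lactone 3,9-diol, (1S,2R,3R,4S,9S,12E) | C=C1CCC[C@H](C)[C@@H](O)[C@@H]2OC(=O)C(=C)[C@@H]2C/C=C(\C)CC[C@@H]1O | intermediate
27 | α-methylene lactone 3,9-diacetate, (1S,2R,3R,4S,9S,12E) | C=C1CCC[C@H](C)[C@@H](OC(C)=O)[C@@H]2OC(=O)C(=C)[C@@H]2C/C=C(\C)CC[C@@H]1OC(C)=O | intermediate
28 | (1S,2R,3R,4S,9S,12R,13R)-3,9-diacetoxy-12,13-epoxycembra-8(19),15(17)-dien-16,2-olide | C=C1CCC[C@H](C)[C@@H](OC(C)=O)[C@@H]2OC(=O)C(=C)[C@@H]2C[C@H]2O[C@]2(C)CC[C@@H]1OC(C)=O | target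

**Count and risks**

Total step count: 20. Longest linear sequence: 17 steps (steps 3 to 9, then 11 to 20).

Steps most likely to fail:

1. Step 14 (bears the label). What may go wrong: intermolecular aldol oligomerisation outcompeting ring closure, or erosion of the threo/Felkin selectivity by the conformational demands of the forming ring. Fallback with known chemistry: make C2–C3 by the intermolecular BF3-promoted silyloxyfuran aldol addition and close the ring at C8–C9 by a Nozaki–Hiyama–Kishi macrocyclisation. It sets out from 3, 11 and 16 and returns at 21.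
 - NaBH4 reduction of 3 should give (2E)-6-hydroxy-3-methylhex-2-en-1-yl acetate F1; 4-methoxybenzyl trichloroacetimidate with catalytic camphorsulfonic acid gives the PMB ether F2.
 - Coupling of F2 with 16 as in step 11 gives the butenolide F3, and iPr3SiOTf/Et3N gives the silyloxyfuran F4.
 - iBu2AlH reduction of 11 gives (2S)-6-iodo-2-methylhept-6-enal F5.
 - BF3·OEt2 at −78 °C should join F4 and F5 to the threo, Felkin aldol adduct F6, which is silylated (Et3SiCl, imidazole) to the triethylsilyl ether F7.
 - DDQ removes the PMB group to give the primary alcohol F8, and Dess–Martin oxidation gives the iodo aldehyde F9.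
 - CrCl2/NiCl2 at high dilution closes the 14-membered ring to the macrocyclic carbinol F10 (C9 epimers).
 - Dess–Martin oxidation gives the macrocyclic enone F11, CBS reduction as in step 9 gives the (9S)-alcohol F12, and iPr3SiOTf/2,6-lutidine at −78 °C gives 21.

2. Step 20. What may go wrong: the conformational bias of the macrocycle overrides the catalyst, so that oxygen is delivered to the wrong face of the C12=C13 alkene. Fallback: the two-step halohydrin route, which places the oxygen on the face opposite to the one attacked first. From 27, NBS in THF/H2O at 0 °C should open the bromonium ion anti at the tertiary C12 to give the (12R,13S)-bromohydrin F13. DBU in CH2Cl2 then closes the epoxide with inversion at C13 and returns the route at 28.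

3. Step 6. What may go wrong: iodonium attack at the terminal alkene carbon, leading to addition products in place of ipso-substitution. Fallback: halogenation by addition–elimination. From 10, Br2 in CH2Cl2 at −78 °C should give the dibromide F14, and NaOMe in MeOH should trigger anti-elimination of the β-silyl bromide to the vinyl bromide F15. F15 enters the chromium coupling of step 7 in place of 11 and returns the route at 12.

Further compounds
F1 | step 14 | (2E)-6-hydroxy-3-methylhex-2-en-1-yl acetate | CC(=O)OC/C=C(\C)CCCO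
F2 | step 14 | (2E)-6-[(4-methoxybenzyl)oxy]-3-methylhex-2-en-1-yl acetate | CC(=O)OC/C=C(\C)CCCOCc1ccc(OC)cc1
F3 | step 14 | 4-{(2E)-6-[(4-methoxybenzyl)oxy]-3-methylhex-2-en-1-yl}furan-2(5H)-one | COc1ccc(COCCC/C(C)=C/CC2=CC(=O)OC2)cc1
F4 | step 14 | triisopropyl[(4-{(2E)-6-[(4-methoxybenzyl)oxy]-3-methylhex-2-en-1-yl}furan-2-yl)oxy]silane | COc1ccc(COCCC/C(C)=C/Cc2coc(O[Si](C(C)C)(C(C)C)C(C)C)c2)cc1
F5 | step 14 | (2S)-6-iodo-2-methylhept-6-enal | O=C[C@@H](C)CCCC(I)=C
F6 | step 14 | (5R)-5-[(1R,2S)-1-hydroxy-6-iodo-2-methylhept-6-en-1-yl]-4-{(2E)-6-[(4-methoxybenzyl)oxy]-3-methylhex-2-en-1-yl}furan-2(5H)-one | C=C(I)CCC[C@H](C)[C@@H](O)[C@@H]1OC(=O)C=C1C/C=C(\C)CCCOCc1ccc(OC)cc1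
F7 | step 14 | triethylsilyl ether of F6 | C=C(I)CCC[C@H](C)[C@@H](O[Si](CC)(CC)CC)[C@@H]1OC(=O)C=C1C/C=C(\C)CCCOCc1ccc(OC)cc1
F8 | step 14 | primary alcohol from F7 | C=C(I)CCC[C@H](C)[C@@H](O[Si](CC)(CC)CC)[C@@H]1OC(=O)C=C1C/C=C(\C)CCCO
F9 | step 14 | iodo aldehyde from F8 | C=C(I)CCC[C@H](C)[C@@H](O[Si](CC)(CC)CC)[C@@H]1OC(=O)C=C1C/C=C(\C)CCC=O
F10 | step 14 | macrocyclic butenolide, 3-OSiEt3, 9-OH (C9 epimers) | C=C1CCC[C@H](C)[C@@H](O[Si](CC)(CC)CC)[C@@H]2OC(=O)C=C2C/C=C(\C)CCC1O
F11 | step 14 | macrocyclic butenolide, 3-OSiEt3, 9-oxo | C=C1CCC[C@H](C)[C@@H](O[Si](CC)(CC)CC)[C@@H]2OC(=O)C=C2C/C=C(\C)CCC1=O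
F12 | step 14 | macrocyclic butenolide, 3-OSiEt3, (9S)-OH | C=C1CCC[C@H](C)[C@@H](O[Si](CC)(CC)CC)[C@@H]2OC(=O)C=C2C/C=C(\C)CC[C@@H]1O
F13 | step 20 | (12R,13S)-13-bromo-12-hydroxy derivative of 27 | C=C1CCC[C@H](C)[C@@H](OC(C)=O)[C@@H]2OC(=O)C(=C)[C@@H]2C[C@H](Br)[C@](C)(O)CC[C@@H]1OC(C)=O
F14 | step 6 | (2S)-6,7-dibromo-N-methoxy-N,2-dimethyl-6-(trimethylsilyl)heptanamide (C6 epimers) | CON(C)C(=O)[C@@H](C)CCCC(Br)(CBr)[Si](C)(C)C
F15 | step 6 | (2S)-6-bromo-N-methoxy-N,2-dimethylhept-6-enamide | CON(C)C(=O)[C@@H](C)CCCC(Br)=C
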